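**Retrosynthetic overview**

- Last step: hydrogenolysis of seven benzyl ethers. The only stereocenter, C-2 (R) of the flavanone, is set one step earlier by enantioselective conjugate addition of a 4-(benzyloxy)phenyl group to a 2-unsubstituted chromone, so no basic step follows it.
- Key disconnection: the bond from flavone C-2 to catechol carbon Cb (Ca is the catechol carbon on flavanone C-6, Cb its neighbour). It is made in one flask by etherification and a palladium-catalysed Truce–Smiles-type O→C shift that joins a bromobiaryl phenol with a 2-sulfonylchromone.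
- Enabling feature: in ring A of the flavanone unit the phenolic O-5 is ortho to C-6, which carries Ca. A chromone hung on O-5 has its C-2 (β-carbon of a vinylogous ester) six atoms round from Cb (Cb–Ca–C-6–C-5–O-5–C-2), and O-5 can leave again as the chelated 5-OH of the target.
- Biaryl bond C-6–Ca: Suzuki–Miyaura coupling of a 6-iodochromone with a 2-bromoarylboronate; Ca and Cb are the two equivalent C–Br carbons of a mirror-symmetric catechol dibromide.
- Ring order: the pyranone of the sulfonylchromone is closed first (step 6), the other pyranone is bought. A temporary dibenzopyran spiro ring is closed and re-opened in step 8; no ring is formed later, the flavanone heterocycle being the bought pyranone, saturated in step 10.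

Key step: step 8

Assumption: the descriptor in the target SMILES corresponds to (2R) at the flavanone carbon (priorities O-1 > aryl > C-3 > H), and the biaryl axis, which carries no descriptor, is treated as not configurationally fixed.

**Route**

Step 1
Reactants: 1 5,7-dihydroxy-4H-chromen-4-one
Product: 2 7-(benzyloxy)-5-hydroxy-4H-chromen-4-one
Conditions: BnBr (1.05 equiv), K2CO3 (1.1 equiv), acetone, 50 °C
Reagents that add atoms: benzyl bromide, BrCc1ccccc1
Why: Williamson etherification at the more acidic, non-chelated 7-OH, while the hydrogen-bonded 5-OH should stay free with one equivalent of base.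

Step 2
Reactants: 2 7-(benzyloxy)-5-hydroxy-4H-chromen-4-one
Product: 3 7-(benzyloxy)-5-hydroxy-6-iodo-4H-chromen-4-one
Conditions: BnMe3N·ICl2 (1.1 equiv), CaCO3, CH2Cl2/MeOH, rt
Reagents that add atoms: benzyltrimethylammonium dichloroiodate, C[N+](C)(C)Cc1ccccc1.Cl[I-]Cl
Why: Electrophilic aromatic iodination of 5-hydroxy-7-alkoxy benzopyranones with this reagent goes ortho to the free chelated 5-OH (C-6, not C-8), and CaCO3 removes the HCl so the pyranone and the benzyl ether should survive.

Step 3
Reactants: 4 4,5-dibromobenzene-1,2-diol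
Product: 5 1,2-bis(benzyloxy)-4,5-dibromobenzene
Conditions: BnBr (2.2 equiv), K2CO3, DMF, 50 °C
Reagents that add atoms: benzyl bromide, BrCc1ccccc1
Why: Double Williamson etherification of the catechol, which keeps the two C–Br carbons equivalent.

Step 4
Reactants: 5 1,2-bis(benzyloxy)-4,5-dibromobenzene
Product: 7 2-[4,5-bis(benzyloxy)-2-bromophenyl]-4,4,5,5-tetramethyl-1,3,2-dioxaborolane, via arylmagnesium chloride 6 (not isolated)
Conditions: i-PrMgCl·LiCl (1.05 equiv), THF, −20 °C; then i-PrOBpin, −20 °C to rt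
Reagents that add atoms: 2-isopropoxy-4,4,5,5-tetramethyl-1,3,2-dioxaborolane, CC(C)OB1OC(C)(C)C(C)(C)O1; isopropylmagnesium chloride–lithium chloride, CC(C)[Mg]Cl.[Li+].[Cl-] (its MgCl stays only in intermediate 6)
Why: Bromine–magnesium exchange at one of two equivalent C–Br bonds is accelerated by the ortho bromine, the 2-bromoaryl Grignard reagent is stable below 0 °C (no aryne), and trapping with the borate ester gives the boronate.

Step 5
Reactants: 3 7-(benzyloxy)-5-hydroxy-6-iodo-4H-chromen-4-one; 7 2-[4,5-bis(benzyloxy)-2-bromophenyl]-4,4,5,5-tetramethyl-1,3,2-dioxaborolane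
Product: 8 7-(benzyloxy)-6-[4,5-bis(benzyloxy)-2-bromophenyl]-5-hydroxy-4H-chromen-4-one
Conditions: PdCl2(dppf) (5 mol %), K3PO4, 1,4-dioxane/H2O (10:1), 70 °C
Reagents that add atoms: none
Why: Suzuki–Miyaura coupling in which zerovalent palladium inserts into the C–I bond much faster than into the electron-rich C–Br bond, so the bromide should remain as the handle for step 8.

Step 6
Reactants: 9 1-[2,4-bis(benzyloxy)-6-hydroxyphenyl]ethan-1-one
Product: 11 5,7-bis(benzyloxy)-2-(methylsulfanyl)-4H-chromen-4-one, via potassium chromene-2-thiolate 10 (not isolated)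
Conditions: KOt-Bu, CS2, THF, 0 °C to rt; then MeI, 0 °C to rt
Reagents that add atoms: carbon disulfide, S=C=S; iodomethane, CI; potassium tert-butoxide, CC(C)(C)[O-].[K+] (its potassium stays only in intermediate 10)
Why: The ketone enolate adds to CS2, the phenoxide closes onto the dithiocarboxylate with loss of hydrosulfide (pyranone ring formed by O-acylation-type cyclisation), and the soft thiolate is S-methylated.

Step 7
Reactants: 11 5,7-bis(benzyloxy)-2-(methylsulfanyl)-4H-chromen-4-one
Product: 12 5,7-bis(benzyloxy)-2-(methanesulfonyl)-4H-chromen-4-one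
Conditions: mCPBA (2.2 equiv), CH2Cl2, 0 °C to rt
Reagents that add atoms: 3-chloroperoxybenzoic acid, OOC(=O)c1cccc(Cl)c1
Why: Sulfide-to-sulfone oxidation, which turns C-2 of the chromone into an addition–elimination acceptor without touching the benzyl ethers.

Step 8
Reactants: 8 7-(benzyloxy)-6-[4,5-bis(benzyloxy)-2-bromophenyl]-5-hydroxy-4H-chromen-4-one; 12 5,7-bis(benzyloxy)-2-(methanesulfonyl)-4H-chromen-4-one
Product: 15 7-(benzyloxy)-6-[4,5-bis(benzyloxy)-2-(5,7-bis(benzyloxy)-4-oxo-4H-chromen-2-yl)phenyl]-5-hydroxy-4H-chromen-4-one, via aryl chromonyl ether 13 (not isolated), via spiroketal 14 (not isolated)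
Conditions: Cs2CO3 (1.1 equiv), DMF, 4 Å MS, rt; then Pd(OAc)2 (10 mol %), PPh3 (20 mol %), HCO2Na (2 equiv), n-Bu4NCl, 90 °C
Reagents that add atoms: none
Why: Proposed new method: Cs2CO3 turns the chelated 5-OH of 8 into a phenoxide that displaces methanesulfinate from C-2 of 12 by addition–elimination (the established way to 2-aryloxychromones), giving ether 13, in which the C–Br carbon and chromone C-2 are joined through Ca, C-6, C-5 and O-5. Zerovalent palladium then inserts into the C–Br bond and the arylpalladium bromide adds across C-2=C-3 of the tethered chromone in a 6-exo-trig carbopalladation (aryl to the doubly oxygenated, β-carbonyl carbon C-2, palladium to C-3), which closes a temporary dibenzopyran ring around a spiro carbon; the palladium enolate either expels the O-5 aryloxide at once (β-heteroatom elimination, formate returning divalent palladium to zerovalent palladium) or is reduced by formate to spiroketal 14, which loses the same aryloxide by E1cB under the hydrogencarbonate present, so both branches end in 15. The net change is a Truce–Smiles-type 1,5 shift of the whole chromonyl group from oxygen to carbon; the closest known reaction types are the intramolecular reductive Heck addition of aryl halides to enones, palladium-catalysed arylative ring opening by β-oxygen elimination and the anionic Truce–Smiles rearrangement, none of them shown on a 2-aryloxychromone. The spiro carbon of 14 is the only new stereocenter, it forms racemic and is destroyed in the elimination, so 15 carries none. The step needs insertion to outrun formate reduction of the arylpalladium bromide, which the short rigid tether and the polarised enol-ether/enone double bond should secure, and it needs cleavage of the exocyclic C-2–O-5 bond instead of the pyranone C-2–O-1 bond, which thermodynamics should secure because only that cleavage gives the aromatic γ-pyrone and a chelated, unstrained phenoxide while the ring-opened alternative can re-close by oxa-Michael addition and funnel to 15.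

Step 9
Reactants: 15 7-(benzyloxy)-6-[4,5-bis(benzyloxy)-2-(5,7-bis(benzyloxy)-4-oxo-4H-chromen-2-yl)phenyl]-5-hydroxy-4H-chromen-4-one
Product: 16 5,7-bis(benzyloxy)-6-[4,5-bis(benzyloxy)-2-(5,7-bis(benzyloxy)-4-oxo-4H-chromen-2-yl)phenyl]-4H-chromen-4-one
Conditions: BnBr, Cs2CO3, n-Bu4NI (cat.), DMF, 50 °C
Reagents that add atoms: benzyl bromide, BrCc1ccccc1
Why: Williamson benzylation of the freed 5-OH under forcing conditions, which removes the acidic, metal-chelating phenol before the palladium-catalysed addition.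

Step 10
Reactants: 16 5,7-bis(benzyloxy)-6-[4,5-bis(benzyloxy)-2-(5,7-bis(benzyloxy)-4-oxo-4H-chromen-2-yl)phenyl]-4H-chromen-4-one; 17 [4-(benzyloxy)phenyl]boronic acid
Product: 18 (2R)-5,7-bis(benzyloxy)-2-[4-(benzyloxy)phenyl]-6-[4,5-bis(benzyloxy)-2-(5,7-bis(benzyloxy)-4-oxo-4H-chromen-2-yl)phenyl]-2,3-dihydro-4H-chromen-4-one
Conditions: Pd(OCOCF3)2 (10 mol %), (S)-t-BuPyOx [(S)-4-tert-butyl-2-(pyridin-2-yl)-4,5-dihydro-1,3-oxazole] (12 mol %), NH4PF6, H2O (5 equiv), ClCH2CH2Cl, 60 °C
Reagents that add atoms: none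
Why: Enantioselective palladium-catalysed conjugate addition of an arylboronic acid to a 2-unsubstituted chromone, in which the chiral pyridine–oxazoline complex of divalent palladium should deliver the aryl group to the face giving (2R) (assigned by analogy with cyclic enones, where this ligand gives the (R)-β-aryl ketone of the same spatial arrangement, and to be confirmed at this stage), while the 2-aryl flavone unit, a hindered β,β-disubstituted acceptor, should not react.

Step 11
Reactants: 18 (2R)-5,7-bis(benzyloxy)-2-[4-(benzyloxy)phenyl]-6-[4,5-bis(benzyloxy)-2-(5,7-bis(benzyloxy)-4-oxo-4H-chromen-2-yl)phenyl]-2,3-dihydro-4H-chromen-4-one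
Product: 19 (2R)-6-[2-(5,7-dihydroxy-4-oxo-4H-chromen-2-yl)-4,5-dihydroxyphenyl]-5,7-dihydroxy-2-(4-hydroxyphenyl)-2,3-dihydro-4H-chromen-4-one
Conditions: H2 (1 atm), 10% Pd on carbon, THF/MeOH, rt
Reagents that add atoms: none
Why: Hydrogenolysis of the seven aryl benzyl ethers under neutral conditions, which should leave the flavone double bond and both ketones intact and cannot epimerise C-2 because no acid or base is present.

**Compound list**

1 | 5,7-dihydroxy-4H-chromen-4-one | O=c1ccoc2cc(O)cc(O)c12 | starting material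
2 | 7-(benzyloxy)-5-hydroxy-4H-chromen-4-one | O=c1ccoc2cc(OCc3ccccc3)cc(O)c12 | intermediate
3 | 7-(benzyloxy)-5-hydroxy-6-iodo-4H-chromen-4-one | O=c1ccoc2cc(OCc3ccccc3)c(I)c(O)c12 | intermediate
4 | 4,5-dibromobenzene-1,2-diol | Oc1cc(Br)c(Br)cc1O | starting material
5 | 1,2-bis(benzyloxy)-4,5-dibromobenzene | Brc1cc(OCc2ccccc2)c(OCc2ccccc2)cc1Br | intermediate
6 | [4,5-bis(benzyloxy)-2-bromophenyl]magnesium chloride | Cl[Mg]c1cc(OCc2ccccc2)c(OCc2ccccc2)cc1Br | intermediate (not isolated)
7 | 2-[4,5-bis(benzyloxy)-2-bromophenyl]-4,4,5,5-tetramethyl-1,3,2-dioxaborolane | CC1(C)OB(OC1(C)C)c1cc(OCc2ccccc2)c(OCc2ccccc2)cc1Br | intermediate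
8 | 7-(benzyloxy)-6-[4,5-bis(benzyloxy)-2-bromophenyl]-5-hydroxy-4H-chromen-4-one | O=c1ccoc2cc(OCc3ccccc3)c(-c3cc(OCc4ccccc4)c(OCc4ccccc4)cc3Br)c(O)c12 | intermediate
9 | 1-[2,4-bis(benzyloxy)-6-hydroxyphenyl]ethan-1-one | CC(=O)c1c(O)cc(OCc2ccccc2)cc1OCc1ccccc1 | starting material
10 | potassium 5,7-bis(benzyloxy)-4-oxo-4H-chromene-2-thiolate | [K+].[S-]c1cc(=O)c2c(OCc3ccccc3)cc(OCc3ccccc3)cc2o1 | intermediate (not isolated)
11 | 5,7-bis(benzyloxy)-2-(methylsulfanyl)-4H-chromen-4-one | CSc1cc(=O)c2c(OCc3ccccc3)cc(OCc3ccccc3)cc2o1 | intermediate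
12 | 5,7-bis(benzyloxy)-2-(methanesulfonyl)-4H-chromen-4-one | CS(=O)(=O)c1cc(=O)c2c(OCc3ccccc3)cc(OCc3ccccc3)cc2o1 | intermediate
13 | 7-(benzyloxy)-6-[4,5-bis(benzyloxy)-2-bromophenyl]-5-{[5,7-bis(benzyloxy)-4-oxo-4H-chromen-2-yl]oxy}-4H-chromen-4-one | O=c1ccoc2cc(OCc3ccccc3)c(-c3cc(OCc4ccccc4)c(OCc4ccccc4)cc3Br)c(Oc3cc(=O)c4c(OCc5ccccc5)cc(OCc5ccccc5)cc4o3)c12 | intermediate (not isolated)
14 | racemic spiroketal: C-2 of a 5,7-bis(benzyloxy)chroman-4-one is also bonded to O-5 of the 7-(benzyloxy)chromone unit and to the former C–Br carbon of the 4,5-bis(benzyloxy)phenyl ring, closing a six-membered dibenzopyran ring through the spiro carbon | O=C1CC2(Oc3cc(OCc4ccccc4)cc(OCc4ccccc4)c13)Oc1c(-c3cc(OCc4ccccc4)c(OCc4ccccc4)cc32)c(OCc2ccccc2)cc2occc(=O)c12 | intermediate (not isolated)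
15 | 7-(benzyloxy)-6-[4,5-bis(benzyloxy)-2-(5,7-bis(benzyloxy)-4-oxo-4H-chromen-2-yl)phenyl]-5-hydroxy-4H-chromen-4-one | O=c1ccoc2cc(OCc3ccccc3)c(-c3cc(OCc4ccccc4)c(OCc4ccccc4)cc3-c3cc(=O)c4c(OCc5ccccc5)cc(OCc5ccccc5)cc4o3)c(O)c12 | intermediate
16 | 5,7-bis(benzyloxy)-6-[4,5-bis(benzyloxy)-2-(5,7-bis(benzyloxy)-4-oxo-4H-chromen-2-yl)phenyl]-4H-chromen-4-one | O=c1ccoc2cc(OCc3ccccc3)c(-c3cc(OCc4ccccc4)c(OCc4ccccc4)cc3-c3cc(=O)c4c(OCc5ccccc5)cc(OCc5ccccc5)cc4o3)c(OCc3ccccc3)c12 | intermediate
17 | [4-(benzyloxy)phenyl]boronic acid | OB(O)c1ccc(OCc2ccccc2)cc1 | starting material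
18 | (2R)-5,7-bis(benzyloxy)-2-[4-(benzyloxy)phenyl]-6-[4,5-bis(benzyloxy)-2-(5,7-bis(benzyloxy)-4-oxo-4H-chromen-2-yl)phenyl]-2,3-dihydro-4H-chromen-4-one | O=C1C[C@H](c2ccc(OCc3ccccc3)cc2)Oc2cc(OCc3ccccc3)c(-c3cc(OCc4ccccc4)c(OCc4ccccc4)cc3-c3cc(=O)c4c(OCc5ccccc5)cc(OCc5ccccc5)cc4o3)c(OCc3ccccc3)c21 | intermediate
19 | (2R)-6-[2-(5,7-dihydroxy-4-oxo-4H-chromen-2-yl)-4,5-dihydroxyphenyl]-5,7-dihydroxy-2-(4-hydroxyphenyl)-2,3-dihydro-4H-chromen-4-one | O=C1C[C@H](c2ccc(O)cc2)Oc2cc(O)c(-c3cc(O)c(O)cc3-c3cc(=O)c4c(O)cc(O)cc4o3)c(O)c21 | target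

**Step count and risks**

Total steps: 11. Longest linear sequence: 7 steps (1 → 2 → 3 → 8 → 15 → 16 → 18 → 19; the branch from 4 is equally long).

Steps most likely to fail:

1. Step 8 (proposed new method). The arylpalladium bromide may be reduced by formate before it inserts (loss of bromine without C–C bond formation). The etherification at the hindered, chelated phenoxide may stall. The spiro intermediate may open in the wrong direction without funnelling back. Fallback with known chemistry, setting out from 8: benzylation of the 5-OH (BnBr, Cs2CO3, DMF, 50 °C) should give 5,7-bis(benzyloxy)-6-[4,5-bis(benzyloxy)-2-bromophenyl]-4H-chromen-4-one F1. Miyaura borylation (Pd2(dba)3, XPhos (2-dicyclohexylphosphino-2′,4′,6′-triisopropylbiphenyl), B2(OH)4, KOAc, EtOH, 80 °C) should give {4,5-bis(benzyloxy)-2-[5,7-bis(benzyloxy)-4-oxo-4H-chromen-6-yl]phenyl}boronic acid F2. Liebeskind–Srogl coupling of F2 with thioether 11 (Pd2(dba)3, tri(2-furyl)phosphine, copper thiophene-2-carboxylate Cu(O2CC4H3S) with monovalent copper, THF, 50 °C) forms the same C-2–Cb bond intermolecularly, and the route is rejoined at 16.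

2. Step 10. Facial selectivity may be poor or insertion slow at the electron-rich, hindered 5,7-dialkoxychromone, with protodeboronation of 17 consuming the aryl donor. Fallback, setting out from 16: racemic conjugate addition of 17 with an achiral catalyst (Pd(OCOCF3)2, 2,2′-bipyridine, aqueous AcOH/THF, 60 °C) should give racemic 5,7-bis(benzyloxy)-2-[4-(benzyloxy)phenyl]-6-[4,5-bis(benzyloxy)-2-(5,7-bis(benzyloxy)-4-oxo-4H-chromen-2-yl)phenyl]-2,3-dihydro-4H-chromen-4-one F3. Resolution by preparative chromatography on a chiral stationary phase then gives the (2R) enantiomer, and the route is rejoined at 18.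

3. Step 5. Transmetalation at the doubly ortho-substituted arylpalladium iodide may be slow, so that protodeboronation of 7 or oxidative addition into a C–Br bond (oligomerisation) takes over. Fallback with reversed polarity, setting out from 3: Miyaura borylation (PdCl2(dppf), B2pin2, KOAc, dioxane, 80 °C) should give 7-(benzyloxy)-5-hydroxy-6-(4,4,5,5-tetramethyl-1,3,2-dioxaborolan-2-yl)-4H-chromen-4-one F4. Mono-coupling of F4 with an excess (3 equiv) of symmetric dibromide 5 (PdCl2(dppf), K3PO4, dioxane/H2O, 70 °C) needs no halogen discrimination, and the route is rejoined at 8.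

Further compounds
F1 | step 8 | 5,7-bis(benzyloxy)-6-[4,5-bis(benzyloxy)-2-bromophenyl]-4H-chromen-4-one | O=c1ccoc2cc(OCc3ccccc3)c(-c3cc(OCc4ccccc4)c(OCc4ccccc4)cc3Br)c(OCc3ccccc3)c12
F2 | step 8 | {4,5-bis(benzyloxy)-2-[5,7-bis(benzyloxy)-4-oxo-4H-chromen-6-yl]phenyl}boronic acid | O=c1ccoc2cc(OCc3ccccc3)c(-c3cc(OCc4ccccc4)c(OCc4ccccc4)cc3B(O)O)c(OCc3ccccc3)c12
F3 | step 10 | racemic 5,7-bis(benzyloxy)-2-[4-(benzyloxy)phenyl]-6-[4,5-bis(benzyloxy)-2-(5,7-bis(benzyloxy)-4-oxo-4H-chromen-2-yl)phenyl]-2,3-dihydro-4H-chromen-4-one | O=C1CC(c2ccc(OCc3ccccc3)cc2)Oc2cc(OCc3ccccc3)c(-c3cc(OCc4ccccc4)c(OCc4ccccc4)cc3-c3cc(=O)c4c(OCc5ccccc5)cc(OCc5ccccc5)cc4o3)c(OCc3ccccc3)c21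
F4 | step 5 | 7-(benzyloxy)-5-hydroxy-6-(4,4,5,5-tetramethyl-1,3,2-dioxaborolan-2-yl)-4H-chromen-4-one | O=c1ccoc2cc(OCc3ccccc3)c(B3OC(C)(C)C(C)(C)O3)c(O)c12
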